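The runs are calculated for an exercise; the scatter is artificial.

At early times grey makes 0.00342 M min⁻¹ of target and red 0.00380 M min⁻¹, although red holds 7.31 times the solid. So for your quick number I would count target in molar terms and set it against the reagent. In south the reagent is the limiting reagent on charge.

| flask | solid substrate | reagent | remark | time |
|---|---|---|---|---|
| grey | 0.013 M | 0.0475 M | run made earlier |  |
| red | 0.095 M | 0.0475 M | run made earlier |  |
| east | 0.015 M | 0.0475 M |  | 8.0 min |
| west | 0.050 M | 0.0475 M |  | 8.0 min |
| south | 0.15 M | 0.0475 M |  | 8.0 min |

| grey: time / min | grey: target / % | red: time / min | red: target / % |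
|---|---|---|---|
| 1.33 | 35 | 0.667 | 5 |
| 2.50 | 41 | 1.00 | 3 |
| 4.00 | 46 | 2.00 | 8 |
| 5.00 | 47 | 3.00 | 12 |
| 6.00 | 47 | 5.00 | 16 |
| 8.00 | 46 | 8.00 | 23 |

(each reading ± 1.5 percentage points)

- the analysis behind the earlier runs scatters by 1.5 percentage points, standard deviation
- at the start none of the solid substrate is in solution
- a reading or a percentage of target counts all its forms, free or not
- "hardly changes" means that all values lie within two and a half points (for a concentration: within two and a half percent of the largest)

- amount of target at the end, in percent of the solid substrate charged for east, west, south, in this order
- how that number moves from the first to the last of them (hardly changes / rises, then falls / falls all the way / rises all the way / falls, then rises)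

Assume that one reagent goes per target, so that the balance reads:

c reagent used = c target

share = c target / c reagent charged = 23% × 0.095 M / 0.0475 M = 46.0%

This fraction of the charged reagent that stands as target is what I call the reagent share. It is a reading from red at 8.0 min, and the scatter of 1.5 percentage points on the solid charged becomes 3 points on the reagent charge. My own reckoning puts the same share on the other flasks:

south: 46.0% × 0.0475 M / 0.15 M = 14.6%

west: 46.0% × 0.0475 M / 0.050 M = 43.7%

East's charge lies below the 0.0219 M this share implies, so there I take grey's 46% instead.

Your forecast says 46%, 42% and 15%, so falls all the way, and it rests on a “rate independent of solid loading while solid remains”. We differ slightly on west and otherwise stand close.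

The flasks give 45.1%, 26.9% and 15.0%, which also falls all the way.

    solid substrate ⇌ dissolved substrate, rate k1*(cs1 - [dissolved substrate]) while solid is left; crystals form when [dissolved substrate] > cs1 (solubility = 20.0 mM, k = 0.0220 s⁻¹)
    dissolved substrate + reagent → target (k = 0.560 L mol⁻¹ s⁻¹)
    2 dissolved substrate → side product (k = 1.60 L mol⁻¹ s⁻¹)
    solid product ⇌ target, rate k4*(cs4 - [target]) while solid is left; crystals form when [target] > cs4 (solubility = 8.80 mM, k = 2.30 s⁻¹)
    reagent ⇌ dormant form (K = 2.30, k = 0.0250 s⁻¹)

South's share comes to 47.4%, beside red's 46.0%, with solid at 14.6%. West's comes to 28.3%, with its solid at 0% by 4.00 min and its target moving from 24.4% then to 26.9% at 8.00 min. The main reason east ends at 45.1% is the step from two dissolved substrate to side product: the same east run without that step gives 94.7%, which covers 90% of what is missing.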